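**Retrosynthetic overview**

- The target is the all-cis (2R,3R,4R)-oxolane. Its CH2OH comes from LiAlH4 reduction of the all-cis oxolane-3-carboxylic acid.
- That acid comes from one hydrogenation of a γ-aryl lactone fused to a 4,5-dihydrofuran. Hydrogenolysis of the benzylic lactone C–O bond releases the ArCH2 group and the CO2H group, and syn addition of H2 anti to that benzyl group sets C-2 and C-3.
- The bicyclic lactone comes from an allylic β-keto ester in the key operation. A carbenoid cyclopropanation closes the lactone and a cyclopropane together, and an iodide-triggered Cloke–Wilson ring expansion turns the cyclopropane into the dihydrofuran.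
- The β-keto ester comes from ethyl 3,4,5-trimethoxybenzoylacetate and (S)-1-(3,4-dimethoxyphenyl)allyl alcohol (veratraldehyde, vinyl Grignard, lipase resolution). The carbinol centre is a relay that is erased later.
- Ring order: lactone and cyclopropane together, then dihydrofuran (the future oxolane) from the cyclopropane, then lactone opened, then dihydrofuran saturated.

Assumption: the SMILES is read as the all-cis (2R,3R,4R) isomer, and the cyclopropanation is assumed to favour the exo mode (aryl anti to the new ring), which is why the (S)-alcohol is used.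

**Route**

Step 1
Reactants: 1 3,4-dimethoxybenzaldehyde
Product: 2 rac-1-(3,4-dimethoxyphenyl)prop-2-en-1-ol
Conditions: CH2=CHMgBr (1.2 equiv), THF, 0 °C; aq. NH4Cl
Reagents that add atoms: vinylmagnesium bromide, C=C[Mg]Br
Why: Grignard 1,2-addition to the aromatic aldehyde gives the secondary allylic alcohol, formed racemic and resolved in step 2.

Step 2
Reactants: 2 rac-1-(3,4-dimethoxyphenyl)prop-2-en-1-ol
Product: 3 (1S)-1-(3,4-dimethoxyphenyl)prop-2-en-1-ol
Conditions: Novozym 435 (immobilised Candida antarctica lipase B), vinyl acetate (3 equiv), MTBE, 30 °C, stopped at about 55 % conversion; chromatography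
Reagents that add atoms: none
Why: Lipase-catalysed kinetic resolution by enantioselective transesterification (Kazlauskas rule, aryl large and vinyl medium) acetylates the (R)-alcohol and leaves the (S)-alcohol, the only external source of chirality in the route.

Step 3
Reactants: 3 (1S)-1-(3,4-dimethoxyphenyl)prop-2-en-1-ol; 4 ethyl 3-oxo-3-(3,4,5-trimethoxyphenyl)propanoate
Product: 5 (1S)-1-(3,4-dimethoxyphenyl)prop-2-en-1-yl 3-oxo-3-(3,4,5-trimethoxyphenyl)propanoate
Conditions: DMAP (0.3 equiv), 4 Å MS, toluene, reflux with removal of EtOH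
Reagents that add atoms: none
Why: DMAP-catalysed transesterification of a β-keto ester exchanges ethanol for the allylic alcohol by acyl–oxygen cleavage only, so the carbinol configuration is retained.

Step 4
Reactants: 5 (1S)-1-(3,4-dimethoxyphenyl)prop-2-en-1-yl 3-oxo-3-(3,4,5-trimethoxyphenyl)propanoate
Product: 8 (3S,3aR)-3-(3,4-dimethoxyphenyl)-6-(3,4,5-trimethoxyphenyl)-3a,4-dihydro-1H,3H-furo[3,4-c]furan-1-one, via phenyliodonium ylide 6 (not isolated), via acylcyclopropane lactone 7 (not isolated)
Conditions: PhI(OAc)2 (1.1 equiv), MgO (2.5 equiv), 4 Å MS, [Cu(MeCN)4]PF6 (5 mol %), ClCH2CH2Cl, 25 to 40 °C; then Bu4NI (0.3 equiv), 75 °C; chromatography removes the minor (3S,3aS) isomer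
Reagents that add atoms: none
Why: Proposed new method: PhI(OAc)2/MgO converts the β-keto ester into ylide 6, the copper carbenoid from 6 cyclopropanates the tethered vinyl group so that the lactone and cyclopropane rings close together (closest known type: Moriarty/Müller intramolecular cyclopropanation of iodonium ylides) with the aryl group at the carbinol carbon exo to minimise allylic strain, which sets C-3a, and iodide then opens the doubly activated cyclopropane at its CH2 and the enolate oxygen recloses by 5-exo-tet O-alkylation (nucleophile-catalysed Cloke–Wilson rearrangement) to the dihydrofuran.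

Step 5
Reactants: 8 (3S,3aR)-3-(3,4-dimethoxyphenyl)-6-(3,4,5-trimethoxyphenyl)-3a,4-dihydro-1H,3H-furo[3,4-c]furan-1-one
Product: 10 (2R,3S,4R)-4-[(3,4-dimethoxyphenyl)methyl]-2-(3,4,5-trimethoxyphenyl)oxolane-3-carboxylic acid, via dihydrofuran acid 9 (not isolated)
Conditions: H2 (20 bar), 10% Pd/C, EtOAc–EtOH, 25 to 40 °C, neutral medium
Reagents that add atoms: none
Why: Heterogeneous catalytic hydrogenation first hydrogenolyses the benzylic lactone C–O bond (erasing the relay centre and giving ArCH2 and CO2H) and then adds H2 syn to the tetrasubstituted enol ether double bond from the face opposite the benzyl group, which sets C-2 and C-3 cis to C-4.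

Step 6
Reactants: 10 (2R,3S,4R)-4-[(3,4-dimethoxyphenyl)methyl]-2-(3,4,5-trimethoxyphenyl)oxolane-3-carboxylic acid
Product: 11 [(2R,3R,4R)-4-[(3,4-dimethoxyphenyl)methyl]-2-(3,4,5-trimethoxyphenyl)oxolan-3-yl]methanol
Conditions: LiAlH4 (3 equiv), THF, 0 to 50 °C; aqueous NaOH work-up
Reagents that add atoms: none
Why: LiAlH4 reduction of the acid proceeds through the lithium carboxylate, which cannot epimerise at C-3, so all three centres are carried through unchanged (the C-3 descriptor changes from S to R only because CH2OH ranks below C-2).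

**Compound list**

1 | 3,4-dimethoxybenzaldehyde | COc1ccc(C=O)cc1OC | starting material
2 | rac-1-(3,4-dimethoxyphenyl)prop-2-en-1-ol | COc1ccc(C(O)C=C)cc1OC | intermediate
3 | (1S)-1-(3,4-dimethoxyphenyl)prop-2-en-1-ol | COc1ccc([C@@H](O)C=C)cc1OC | intermediate
4 | ethyl 3-oxo-3-(3,4,5-trimethoxyphenyl)propanoate | CCOC(=O)CC(=O)c1cc(OC)c(OC)c(OC)c1 | starting material
5 | (1S)-1-(3,4-dimethoxyphenyl)prop-2-en-1-yl 3-oxo-3-(3,4,5-trimethoxyphenyl)propanoate | COc1ccc([C@@H](OC(=O)CC(=O)c2cc(OC)c(OC)c(OC)c2)C=C)cc1OC | intermediate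
6 | phenyliodonium ylide of 5 (PhI+ on the carbanionic carbon between the two carbonyl groups) | COc1ccc([C@@H](OC(=O)[C-]([I+]c2ccccc2)C(=O)c2cc(OC)c(OC)c(OC)c2)C=C)cc1OC | intermediate
7 | (1R,4S,5S)-4-(3,4-dimethoxyphenyl)-1-(3,4,5-trimethoxybenzoyl)-3-oxabicyclo[3.1.0]hexan-2-one (aryl at C-4 anti to the cyclopropane CH2) | COc1ccc([C@H]2OC(=O)[C@]3(C(=O)c4cc(OC)c(OC)c(OC)c4)C[C@H]23)cc1OC | intermediate
8 | (3S,3aR)-3-(3,4-dimethoxyphenyl)-6-(3,4,5-trimethoxyphenyl)-3a,4-dihydro-1H,3H-furo[3,4-c]furan-1-one (H-3 and H-3a trans) | COc1ccc([C@H]2OC(=O)C3=C(c4cc(OC)c(OC)c(OC)c4)OC[C@H]23)cc1OC | intermediate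
9 | (4R)-4-[(3,4-dimethoxyphenyl)methyl]-2-(3,4,5-trimethoxyphenyl)-4,5-dihydrofuran-3-carboxylic acid | COc1ccc(C[C@H]2COC(c3cc(OC)c(OC)c(OC)c3)=C2C(O)=O)cc1OC | intermediate
10 | (2R,3S,4R)-4-[(3,4-dimethoxyphenyl)methyl]-2-(3,4,5-trimethoxyphenyl)oxolane-3-carboxylic acid (all-cis) | COc1ccc(C[C@H]2CO[C@@H](c3cc(OC)c(OC)c(OC)c3)[C@H]2C(O)=O)cc1OC | intermediate
11 | [(2R,3R,4R)-4-[(3,4-dimethoxyphenyl)methyl]-2-(3,4,5-trimethoxyphenyl)oxolan-3-yl]methanol (all-cis) | COc1ccc(C[C@H]2CO[C@@H](c3cc(OC)c(OC)c(OC)c3)[C@H]2CO)cc1OC | target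

**Step count and risks**

Total steps: 6. Longest linear sequence: 6 (1 to 11).

Step 4 is the most likely to fail. The risks are incomplete ylide formation in the flask, carbenoid attack on the electron-rich arene instead of the alkene, a modest exo/endo ratio, and iodide-induced scrambling at the benzylic lactone carbon. Any endo product, or scrambled material that co-elutes, lowers the final enantiomeric purity, because the relay centre is erased in step 5. The fallback sets out from 5 and comes back at 8. Regitz diazo transfer (4-acetamidobenzenesulfonyl azide, Et3N, MeCN) gives the diazo keto ester (1S)-1-(3,4-dimethoxyphenyl)prop-2-en-1-yl 2-diazo-3-oxo-3-(3,4,5-trimethoxyphenyl)propanoate F1. Slow addition of it to [Cu(MeCN)4]PF6 in refluxing CH2Cl2 gives cyclopropane 7, now isolated and freed from its endo diastereomer by chromatography or crystallisation. A separate Bu4NI-promoted ring expansion then gives 8.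

Step 5 is the second risk. The tetrasubstituted push–pull double bond may reduce slowly, and forcing conditions could hydrogenolyse the benzylic C-2–O bond of 10. The fallback sets out from 8 and comes back at 11. Ionic hydrogenolysis (Et3SiH, CF3CO2H, CH2Cl2, 0 °C) cleaves only the benzylic lactone C–O bond and gives acid 9 as an isolated compound. Me3SiCHN2 converts it into methyl (4R)-4-[(3,4-dimethoxyphenyl)methyl]-2-(3,4,5-trimethoxyphenyl)-4,5-dihydrofuran-3-carboxylate F2. Hydrogenation over Rh/Al2O3 (50 bar H2), which saturates the enol ether but spares benzylic ethers, gives methyl (2R,3S,4R)-4-[(3,4-dimethoxyphenyl)methyl]-2-(3,4,5-trimethoxyphenyl)oxolane-3-carboxylate F3. LiAlH4 reduces it to 11.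

Step 3 is the third risk. Heating an electron-rich secondary allylic β-keto ester may trigger Carroll rearrangement or allylic transposition. The fallback sets out from 3 and comes back at 5. Ac2O/pyridine gives (1S)-1-(3,4-dimethoxyphenyl)prop-2-en-1-yl acetate F4. Its lithium enolate (LiN(SiMe3)2, 2.2 equiv, THF, −78 °C) is acylated with 3,4,5-trimethoxybenzoyl chloride in a crossed Claisen condensation, which gives 5 without heating.

**Further compounds**

F1 | step 4 | (1S)-1-(3,4-dimethoxyphenyl)prop-2-en-1-yl 2-diazo-3-oxo-3-(3,4,5-trimethoxyphenyl)propanoate | COc1ccc([C@@H](OC(=O)C(=[N+]=[N-])C(=O)c2cc(OC)c(OC)c(OC)c2)C=C)cc1OC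
F2 | step 5 | methyl (4R)-4-[(3,4-dimethoxyphenyl)methyl]-2-(3,4,5-trimethoxyphenyl)-4,5-dihydrofuran-3-carboxylate | COc1ccc(C[C@H]2COC(c3cc(OC)c(OC)c(OC)c3)=C2C(=O)OC)cc1OC
F3 | step 5 | methyl (2R,3S,4R)-4-[(3,4-dimethoxyphenyl)methyl]-2-(3,4,5-trimethoxyphenyl)oxolane-3-carboxylate | COc1ccc(C[C@H]2CO[C@@H](c3cc(OC)c(OC)c(OC)c3)[C@H]2C(=O)OC)cc1OC
F4 | step 3 | (1S)-1-(3,4-dimethoxyphenyl)prop-2-en-1-yl acetate | COc1ccc([C@@H](OC(C)=O)C=C)cc1OC
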